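## Structural features

The target is a flavone: benzene ring A is fused at C4a/C8a to the 4-pyranone ring C, which carries benzene ring B at C2. Ring A is hexasubstituted; besides the two fusion carbons it bears OMe at C5, a free OH at C6 and OMe at C7 and C8, so five of its six carbons carry oxygen. Ring B is joined through C1', flanked by a free 2'-OH and a 6'-OMe; the C2–C1' bond is hindered but is taken to rotate freely, and the molecule has no stereocentre. The fragile points are the C5 methyl ether peri to the C4 carbonyl (stripped by boron and aluminium halides), the C2=C3 bond (over-reduction), and the C6/C8a oxygen pair, which is a hydroquinone once both are free and then oxidises to a quinone. The real difficulty is not ring C but the regiodefined ring A: the C6 oxygen must be told apart from three methyl ethers, two of them its direct neighbours. The key step uses the fact that the C6 oxygen is para to the C8a oxygen with C7–OMe and C8–OMe between them. That four-carbon unit is a 3,4-dimethoxy-2-silyloxyfuran: its ring oxygen becomes the C6 hydroxyl, its silyloxy group the C8a oxygen, and an alkyne supplies C5 with its methoxy group and C4a with the C4 carbonyl.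

## Logic of the disconnections

22 to 21. The two phenolic oxygens (O6 and O2') are given benzyl groups. Benzyl leaves by hydrogenolysis, so no Lewis acid ever meets the C5 methyl ether, and one operation frees both phenols. The forward step must spare the C2=C3 bond.

21 to 19. The O1–C2 bond is cut, opening the pyranone to an aryl ynone whose C8a oxygen is a silyl ether. This removes ring C and exposes C4–C3 for a convergent cut. The forward closure must go 6-endo at C2 and not 5-exo at C3, so aprotic fluoride is chosen.

19 to 14 and 17. The C4–C3 bond is cut between the carbonyl carbon and the alkyne, separating ring A with its carbonyl from ring B with its two-carbon link. The gain is full convergence. The forward step asks the acetylide 18 to add once to a carbonyl flanked by two ortho substituents; the N-methoxy-N-methylamide holds the tetrahedral chelate until work-up.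

14 to 13. The O6–benzyl bond is cut. This capping costs one step but keeps the C6 and C8a oxygens from ever being free together, saves the second equivalent of 18 that a free phenol would consume, and is removed together with the ring B benzyl. The alkylation must leave the aryl silyl ether intact.

13 to 6 and 11. Ring A is cut at C8a–C4a and C6–C5, and the C6 oxygen is reconnected to C8a as the ring oxygen of a furan. A hexasubstituted benzene with all six substituents already differentiated thus falls to two small pieces. The forward step needs the right orientation of the two partners, the right direction of bridge opening, and enough reactivity from a donor-substituted alkyne. The atom mapping of 6, 11 and 13 onto the target numbering was checked position by position and holds; no structural correction is needed.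

6 to 5, 4, 3, then 1 and 2. The Si–O bond, the O4–methyl bond, the C3–C4 bond of the furanone and an ester C–O bond are cut in turn. The ring closure must favour enolisation on the methoxyacetyl side, and the methylation must go to the vinylogous acid oxygen.

11 to 9 to 7. The bond between the alkyne carbon and the carbonyl carbon is cut, then the alkyne is traced to a chloroacetal by two eliminations. The alkyne 9 is isolated so that 10 is free of amine and alkoxide, which would otherwise consume the carbamoyl chloride.

17 to 16 to 15. The terminal alkyne carbon is removed (one-carbon homologation of an aldehyde), then the O2'–benzyl bond. The homologation must tolerate a di-ortho-substituted, electron-rich aldehyde.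

## Other disconnections considered

Alternative 1: Ring C is cut at C4–C3 and at the oxygen on C2, and C2, C3 and C4 are stored in an isoxazole. In the forward step the ring A nitrile oxide A2, made in the flask, would add to alkyne 17 to give the 3,5-diarylisoxazole A1.
- In favour: the orientation of nitrile oxide additions to terminal alkynes is dependable, and a di-ortho-substituted aryl nitrile oxide resists dimerisation. The same alkyne 17 serves, and the isoxazole tolerates most later conditions.
- Equal or better: it avoids adding an acetylide to a di-ortho-substituted carbonyl, and its key step has closer precedent than the dienophile of the chosen plan.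
- Against: A2 already contains ring A with five oxygens differentiated (two MOM, three methyl), so the central problem is left to classical arene chemistry. After the key step the N–O bond must be cleaved (Mo(CO)6, since hydrogen would also attack the benzyl ether), nitrogen hydrolysed off C4, both MOM groups removed, ring C closed by dehydration and the benzyl removed. Once the MOM groups are off, the C6 and C8a hydroxyls are free together.
- Comparison: structurally it solves only ring C; mechanistically it is at least as secure; in step count it is longer both before and after the key step.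

Alternative 2: The cut is at C2–C1' and C2'–O. Fluoride would release the methoxy-substituted aryne from A5; the carboxylate of chromone acid A4 would add through oxygen at the aryne carbon remote from the methoxy group, and the aryl anion would add to C2, giving the 3-aroylcoumarin A3.
- In favour: the hindered C2–C1' bond forms under mild conditions, and the methoxy group should steer the aryne to exactly the 2'-O/6'-OMe pattern.
- Equal or better: ring B needs no protecting group, because the lactone masks O2'; A5 is a simple reagent.
- Against: A4 again requires the fully differentiated ring A beforehand. A3 is not a flavone: the pyranone is open and an extra carboxyl carbon is locked in the coumarin. Reaching 22 needs re-closure of O1–C2 by oxa-Michael addition, lactone opening, decarboxylation and a dehydrogenation to restore C2=C3, plus debenzylation.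
- Comparison: mechanistically elegant and regiochemically sound, but it builds no part of ring A and has the poorest step economy after the key step.

Alternative 3: Three bonds are cut at once: C8a–O1, C4a–C4 and O1–C2. Fluoride would generate the symmetric ring A aryne from A7; the carboxylate of arylpropiolic acid A8 (from 17 and CO2) would add, the aryl anion would take the acyl carbon, and the o-acylphenoxide would close ring C to give the acetonide flavone A6.
- In favour: a symmetric aryne poses no orientation problem, and no hindered amide addition is needed.
- Equal or better: three bonds in one operation and only three steps after the key step (acetonide removal, methylation, hydrogenolysis) against four in the chosen plan.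
- Against: A7 is itself a hexasubstituted benzene (silyl, triflate, four oxygens) needing a multistep synthesis. Both aryne carbons are flanked by methoxy groups, and the acyl shift through a four-membered transition state must outrun simple protonation to the aryl ester. After acetonide removal, O7 must be methylated in the presence of O6; this rests on the higher acidity of the 7-OH and is a selectivity question the chosen plan never faces. The final 6-endo closure carries the same risk as step 12.
- Comparison: more convergent in the key step, but ring A is not built, and C6 is differentiated late instead of from the outset.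

Key step: step 7

Remark on the chemistry: no stable atropisomer about C2–C1' is assumed, so no stereochemical element needs control. Compound 11 is an alkynoic N-methoxy-N-methylamide (a propiolamide), not an N-alkynyl amide.

## Route

Step 1
Reactants: 1 methyl glycolate; 2 methoxyacetyl chloride
Product: 3 methyl 2-[(2-methoxyacetyl)oxy]acetate
Conditions: Et3N, DMAP (cat.), CH2Cl2, 0 °C to rt
Reagents that add atoms: none
Why: O-acylation of a primary alcohol by an acid chloride (nucleophilic acyl substitution); nothing else in either partner competes.

Step 2
Reactants: 3 methyl 2-[(2-methoxyacetyl)oxy]acetate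
Product: 4 4-hydroxy-3-methoxyfuran-2(5H)-one
Conditions: KOtBu, THF, 0 °C to rt; then 1 M HCl
Reagents that add atoms: none
Why: Dieckmann condensation: the enolate of the methoxyacetyl unit attacks the methyl ester carbonyl (5-exo-trig) and the closure is pulled forward by formation of the acidic tetronate anion.

Step 3
Reactants: 4 4-hydroxy-3-methoxyfuran-2(5H)-one
Product: 5 3,4-dimethoxyfuran-2(5H)-one
Conditions: Me2SO4, K2CO3, acetone, reflux
Reagents that add atoms: dimethyl sulfate, COS(=O)(=O)OC
Why: O-alkylation of a vinylogous carboxylic acid; a hard methylating agent should go to O4 of the tetronate, and C3 is blocked against C-methylation by its methoxy group.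

Step 4
Reactants: 5 3,4-dimethoxyfuran-2(5H)-one
Product: 6 tert-butyl[(3,4-dimethoxyfuran-2-yl)oxy]dimethylsilane
Conditions: TBSOTf, Et3N, CH2Cl2, 0 °C; pentane, filtration under Ar, used directly
Reagents that add atoms: tert-butyldimethylsilyl trifluoromethanesulfonate, CC(C)(C)[Si](C)(C)OS(=O)(=O)C(F)(F)F
Why: Soft enolisation: silylation of the lactone carbonyl and removal of a C5 proton by the amine gives the aromatic 2-silyloxyfuran, the standard preparation of such dienes from butenolides.

Step 5
Reactants: 7 chloroacetaldehyde dimethyl acetal
Product: 9 methoxyethyne, via sodium methoxyacetylide 8 (not isolated)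
Conditions: NaNH2 (3 equiv), liquid NH3, −33 °C; NH3 evaporated; cold satd aq NaCl, distilled into a −78 °C trap, taken up in dry THF
Reagents that add atoms: none
Why: Two base-induced eliminations (methanol, then HCl) and deprotonation of the alkyne give the sodium acetylide; hydrolysis and distillation deliver the volatile ynol ether free of amine and alkoxide.

Step 6
Reactants: 9 methoxyethyne
Product: 11 N,3-dimethoxy-N-methylprop-2-ynamide, via lithium methoxyacetylide 10 (not isolated)
Conditions: n-BuLi, THF, −78 °C; ClC(=O)N(OMe)Me, −78 to 0 °C; pH 7 buffer; rapid chromatography on Et3N-deactivated SiO2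
Reagents that add atoms: N-methoxy-N-methylcarbamoyl chloride, CON(C)C(Cl)=O
Why: Acylation of an alkynyllithium by a carbamoyl chloride (nucleophilic acyl substitution); with no amine or alkoxide present the acetylide is the only nucleophile, and the product is kept away from acid because the ynol ether hydrates easily.

Step 7
Reactants: 6 tert-butyl[(3,4-dimethoxyfuran-2-yl)oxy]dimethylsilane; 11 N,3-dimethoxy-N-methylprop-2-ynamide
Product: 13 2-[(tert-butyldimethylsilyl)oxy]-5-hydroxy-N,3,4,6-tetramethoxy-N-methylbenzamide, via 7-oxanorbornadiene cycloadduct 12 (not isolated)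
Conditions: 6 (1.5 equiv), PhMe, 90 °C, sealed tube, Ar
Reagents that add atoms: none
Why: Diels–Alder cycloaddition of a 2-silyloxyfuran with an acetylenic carbonyl compound followed by opening of the oxygen bridge, the known route from such furans to 4-silyloxyphenols; the donor-substituted alkyne used here is an untested member of that dienophile class. The three oxygen donors put the largest HOMO coefficient of 6 at C5, and the push–pull polarisation of 11 makes the methoxy-bearing carbon its electrophilic end, so furan C5 bonds there (C6–C5 of the target) and the silyloxy carbon bonds to the carbon next to the carbonyl (C8a–C4a). The carbocycle closes as a [4+2] cycloaddition, probably asynchronous: a vinylogous Mukaiyama–Michael bond first, then 6-exo-trig capture of the silyloxy oxocarbenium ion by the allenolate. Adduct 12 ionises at the bridgehead that carries both the bridge oxygen and the silyloxy group, and loss of the single proton at the other bridgehead aromatises the ring, leaving the bridge oxygen as the free C6 hydroxyl and silicon on the C8a oxygen. No stereocentre remains, since both bridgehead centres of racemic 12 are destroyed on aromatisation. The selectivities needed are the orientation of addition, secured by the matched polarisation of the two partners, and the direction of bridge opening, secured by the silyloxy group on the ketal carbon. A methyl ynol ether has no hydrogen placed for retro-ene loss of an alkene to a ketene, so heating is permissible.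

Step 8
Reactants: 13 2-[(tert-butyldimethylsilyl)oxy]-5-hydroxy-N,3,4,6-tetramethoxy-N-methylbenzamide
Product: 14 5-(benzyloxy)-2-[(tert-butyldimethylsilyl)oxy]-N,3,4,6-tetramethoxy-N-methylbenzamide
Conditions: BnBr, K2CO3, acetone, 45 °C
Reagents that add atoms: benzyl bromide, BrCc1ccccc1
Why: Williamson etherification of the only free phenol; the aryl silyl ether, shielded by its two ortho neighbours, should survive anhydrous carbonate in acetone.

Step 9
Reactants: 15 2-hydroxy-6-methoxybenzaldehyde
Product: 16 2-(benzyloxy)-6-methoxybenzaldehyde
Conditions: BnBr, K2CO3, DMF, rt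
Reagents that add atoms: benzyl bromide, BrCc1ccccc1
Why: Williamson etherification of a salicylaldehyde-type phenol; the aldehyde is inert to these conditions.

Step 10
Reactants: 16 2-(benzyloxy)-6-methoxybenzaldehyde
Product: 17 1-(benzyloxy)-2-ethynyl-3-methoxybenzene
Conditions: dimethyl (1-diazo-2-oxopropyl)phosphonate, K2CO3, MeOH, rt
Reagents that add atoms: dimethyl (1-diazo-2-oxopropyl)phosphonate, COP(=O)(OC)C(=[N+]=[N-])C(C)=O
Why: Ohira–Bestmann variant of the Seyferth–Gilbert homologation: the diazophosphonate anion released by methanolysis olefinates the aldehyde, and loss of N2 with 1,2-hydrogen shift gives the terminal alkyne under mild base.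

Step 11
Reactants: 17 1-(benzyloxy)-2-ethynyl-3-methoxybenzene; 14 5-(benzyloxy)-2-[(tert-butyldimethylsilyl)oxy]-N,3,4,6-tetramethoxy-N-methylbenzamide
Product: 19 1-{5-(benzyloxy)-2-[(tert-butyldimethylsilyl)oxy]-3,4,6-trimethoxyphenyl}-3-[2-(benzyloxy)-6-methoxyphenyl]prop-2-yn-1-one, via lithium arylacetylide 18 (not isolated)
Conditions: 17 (1.3 equiv), n-BuLi (1.25 equiv), THF, −78 °C; then 14, −78 to 0 °C; aq NH4Cl
Reagents that add atoms: none
Why: Ketone synthesis from an N-methoxy-N-methylamide: the slender sp-hybridised nucleophile can reach the di-ortho-substituted carbonyl, and the lithium chelate of the tetrahedral adduct prevents a second addition.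

Step 12
Reactants: 19 1-{5-(benzyloxy)-2-[(tert-butyldimethylsilyl)oxy]-3,4,6-trimethoxyphenyl}-3-[2-(benzyloxy)-6-methoxyphenyl]prop-2-yn-1-one
Product: 21 6-(benzyloxy)-2-[2-(benzyloxy)-6-methoxyphenyl]-5,7,8-trimethoxy-4H-chromen-4-one, via potassium phenoxide ynone 20 (not isolated)
Conditions: KF (spray-dried), 18-crown-6, dry DMF, rt; then water
Reagents that add atoms: none
Why: Fluoride desilylation followed by intramolecular oxa-Michael addition (6-endo-dig) of the C8a phenoxide to the ynone; in aprotic medium 5-exo attack would give an unstabilised vinyl anion that reverts, whereas 6-endo attack gives a stabilised allenolate, so the pyranone should dominate.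

Step 13
Reactants: 21 6-(benzyloxy)-2-[2-(benzyloxy)-6-methoxyphenyl]-5,7,8-trimethoxy-4H-chromen-4-one
Product: 22 6-hydroxy-2-(2-hydroxy-6-methoxyphenyl)-5,7,8-trimethoxy-4H-chromen-4-one (6,2'-dihydroxy-5,7,8,6'-tetramethoxyflavone)
Conditions: H2 (1 atm), 10% Pd/C, EtOAc–MeOH, rt
Reagents that add atoms: none
Why: Catalytic hydrogenolysis of two aryl benzyl ethers; the pyranone double bond of flavones normally survives these mild conditions and no Lewis acid touches the C5 methyl ether.

## Compound list

1 | methyl glycolate | COC(=O)CO | starting material
2 | methoxyacetyl chloride | COCC(Cl)=O | starting material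
3 | methyl 2-[(2-methoxyacetyl)oxy]acetate | COCC(=O)OCC(=O)OC | intermediate
4 | 4-hydroxy-3-methoxyfuran-2(5H)-one | COC1=C(O)COC1=O | intermediate
5 | 3,4-dimethoxyfuran-2(5H)-one | COC1=C(OC)C(=O)OC1 | intermediate
6 | tert-butyl[(3,4-dimethoxyfuran-2-yl)oxy]dimethylsilane | COc1coc(O[Si](C)(C)C(C)(C)C)c1OC | intermediate
7 | chloroacetaldehyde dimethyl acetal | COC(CCl)OC | starting material
8 | sodium methoxyacetylide | COC#C[Na] | intermediate
9 | methoxyethyne | COC#C | intermediate
10 | lithium methoxyacetylide | COC#C[Li] | intermediate
11 | N,3-dimethoxy-N-methylprop-2-ynamide | COC#CC(=O)N(C)OC | intermediate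
12 | 1-[(tert-butyldimethylsilyl)oxy]-N,3,5,6-tetramethoxy-N-methyl-7-oxabicyclo[2.2.1]hepta-2,5-diene-2-carboxamide (racemic) | CON(C)C(=O)C1=C(OC)C2OC1(O[Si](C)(C)C(C)(C)C)C(OC)=C2OC | intermediate
13 | 2-[(tert-butyldimethylsilyl)oxy]-5-hydroxy-N,3,4,6-tetramethoxy-N-methylbenzamide | CON(C)C(=O)c1c(O[Si](C)(C)C(C)(C)C)c(OC)c(OC)c(O)c1OC | intermediate
14 | 5-(benzyloxy)-2-[(tert-butyldimethylsilyl)oxy]-N,3,4,6-tetramethoxy-N-methylbenzamide | CON(C)C(=O)c1c(O[Si](C)(C)C(C)(C)C)c(OC)c(OC)c(OCc2ccccc2)c1OC | intermediate
15 | 2-hydroxy-6-methoxybenzaldehyde | COc1cccc(O)c1C=O | starting material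
16 | 2-(benzyloxy)-6-methoxybenzaldehyde | COc1cccc(OCc2ccccc2)c1C=O | intermediate
17 | 1-(benzyloxy)-2-ethynyl-3-methoxybenzene | COc1cccc(OCc2ccccc2)c1C#C | intermediate
18 | lithium [2-(benzyloxy)-6-methoxyphenyl]acetylide | COc1cccc(OCc2ccccc2)c1C#C[Li] | intermediate
19 | 1-{5-(benzyloxy)-2-[(tert-butyldimethylsilyl)oxy]-3,4,6-trimethoxyphenyl}-3-[2-(benzyloxy)-6-methoxyphenyl]prop-2-yn-1-one | COc1cccc(OCc2ccccc2)c1C#CC(=O)c1c(O[Si](C)(C)C(C)(C)C)c(OC)c(OC)c(OCc2ccccc2)c1OC | intermediate
20 | potassium 4-(benzyloxy)-2-{3-[2-(benzyloxy)-6-methoxyphenyl]prop-2-ynoyl}-3,5,6-trimethoxyphenoxide | COc1cccc(OCc2ccccc2)c1C#CC(=O)c1c([O-])c(OC)c(OC)c(OCc2ccccc2)c1OC.[K+] | intermediate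
21 | 6-(benzyloxy)-2-[2-(benzyloxy)-6-methoxyphenyl]-5,7,8-trimethoxy-4H-chromen-4-one | COc1cccc(OCc2ccccc2)c1-c1cc(=O)c2c(OC)c(OCc3ccccc3)c(OC)c(OC)c2o1 | intermediate
22 | 6-hydroxy-2-(2-hydroxy-6-methoxyphenyl)-5,7,8-trimethoxy-4H-chromen-4-one | COc1cccc(O)c1-c1cc(=O)c2c(OC)c(O)c(OC)c(OC)c2o1 | target

## Step count and least certain steps

Total step count: 13. Longest linear sequence: 9 steps (steps 1, 2, 3, 4, 7, 8, 11, 12, 13).

**Step 7 (key step).** The methoxy donor lowers the electrophilicity of the alkyne, so thermal desilylation or decomposition of the furan may outrun cycloaddition. Alternatively the reaction may stop at the open Mukaiyama–Michael stage, with silicon passing to the amide enolate and no ring closure. The fallback forms the same two bonds by a polar annulation and sets out from 5 (with 11). Deprotonation of 5 at C5 with lithium diisopropylamide in THF at −78 °C gives the lithiated tetronate, which should add to the methoxy-bearing carbon of 11; the resulting alkenyl anion closes onto the lactone carbonyl, the alkoxide collapses with opening of the bridge, and tautomerisation followed by reductive work-up (aq Na2S2O4) should give 2,5-dihydroxy-N,3,4,6-tetramethoxy-N-methylbenzamide F1. One equivalent of BnBr with K2CO3 in acetone should alkylate the hydroxyl that is not hydrogen-bonded to the amide, giving 5-(benzyloxy)-2-hydroxy-N,3,4,6-tetramethoxy-N-methylbenzamide F2. Silylation with TBSCl and imidazole in DMF returns to the route at 14.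

**Step 6.** The carbamoyl chloride is a weak electrophile, so acylation may be slow enough for the alkoxyacetylide to decompose on warming. The fallback sets out from 10 and uses methyl chloroformate, a much stronger acylating agent, to give methyl 3-methoxyprop-2-ynoate F3; the ester is also the stronger acceptor for the cycloaddition. Heating F3 with 6 as in step 7 should give methyl 2-[(tert-butyldimethylsilyl)oxy]-5-hydroxy-3,4,6-trimethoxybenzoate F4, and benzylation as in step 8 gives methyl 5-(benzyloxy)-2-[(tert-butyldimethylsilyl)oxy]-3,4,6-trimethoxybenzoate F5. Addition of 18 to F5 with BF3·OEt2 in THF at −78 °C, where the two ortho groups and the low temperature hold back a second addition, returns to the route at 19.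

**Step 11.** Addition to the di-ortho-substituted amide may be slow, and the acetylide may then act as a base, inducing loss of the N-methoxy group as formaldehyde. The fallback sets out from 14 and replaces the acyl substitution by an addition–oxidation sequence. Reduction with i-Bu2AlH in THF at −78 °C should give 5-(benzyloxy)-2-[(tert-butyldimethylsilyl)oxy]-3,4,6-trimethoxybenzaldehyde F6. Addition of 18 gives racemic 1-{5-(benzyloxy)-2-[(tert-butyldimethylsilyl)oxy]-3,4,6-trimethoxyphenyl}-3-[2-(benzyloxy)-6-methoxyphenyl]prop-2-yn-1-ol F7, and oxidation with MnO2 in CH2Cl2 returns to the route at 19.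

**Step 12.** Traces of proton donors may allow 5-exo-dig closure at C3 to a benzofuranone, or desilylation of the hindered aryl silyl ether may stall. The fallback sets out from 19 and fixes the site of attack before the phenol is freed. Diethylamine in ethanol should add to the ynone to give (E)-1-{5-(benzyloxy)-2-[(tert-butyldimethylsilyl)oxy]-3,4,6-trimethoxyphenyl}-3-[2-(benzyloxy)-6-methoxyphenyl]-3-(diethylamino)prop-2-en-1-one F8. Bu4NF buffered with acetic acid in THF then frees the phenol, which can only add to the amine-bearing carbon and expel diethylamine (addition–elimination), returning to the route at 21.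

**Step 2.** Enolisation at the glycolate methylene may divert the substrate into acyl migration or intermolecular Claisen oligomers. The fallback sets out from 2 and forms the C3–C4 bond intermolecularly. Methanolysis of 2 (MeOH, pyridine) gives methyl methoxyacetate F9; its lithium enolate (lithium diisopropylamide, 2 equiv, THF, −78 °C) is acylated with acetoxyacetyl chloride to give methyl 4-acetoxy-2-methoxy-3-oxobutanoate F10. HCl in methanol removes the acetate and the hydroxy keto ester lactonises, returning to the route at 4.

## Further compounds

F1 | step 7 | 2,5-dihydroxy-N,3,4,6-tetramethoxy-N-methylbenzamide | CON(C)C(=O)c1c(O)c(OC)c(OC)c(O)c1OC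
F2 | step 7 | 5-(benzyloxy)-2-hydroxy-N,3,4,6-tetramethoxy-N-methylbenzamide | CON(C)C(=O)c1c(O)c(OC)c(OC)c(OCc2ccccc2)c1OC
F3 | step 6 | methyl 3-methoxyprop-2-ynoate | COC#CC(=O)OC
F4 | step 6 | methyl 2-[(tert-butyldimethylsilyl)oxy]-5-hydroxy-3,4,6-trimethoxybenzoate | COC(=O)c1c(O[Si](C)(C)C(C)(C)C)c(OC)c(OC)c(O)c1OC
F5 | step 6 | methyl 5-(benzyloxy)-2-[(tert-butyldimethylsilyl)oxy]-3,4,6-trimethoxybenzoate | COC(=O)c1c(O[Si](C)(C)C(C)(C)C)c(OC)c(OC)c(OCc2ccccc2)c1OC
F6 | step 11 | 5-(benzyloxy)-2-[(tert-butyldimethylsilyl)oxy]-3,4,6-trimethoxybenzaldehyde | O=Cc1c(O[Si](C)(C)C(C)(C)C)c(OC)c(OC)c(OCc2ccccc2)c1OC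
F7 | step 11 | 1-{5-(benzyloxy)-2-[(tert-butyldimethylsilyl)oxy]-3,4,6-trimethoxyphenyl}-3-[2-(benzyloxy)-6-methoxyphenyl]prop-2-yn-1-ol (racemic) | COc1cccc(OCc2ccccc2)c1C#CC(O)c1c(O[Si](C)(C)C(C)(C)C)c(OC)c(OC)c(OCc2ccccc2)c1OC
F8 | step 12 | (E)-1-{5-(benzyloxy)-2-[(tert-butyldimethylsilyl)oxy]-3,4,6-trimethoxyphenyl}-3-[2-(benzyloxy)-6-methoxyphenyl]-3-(diethylamino)prop-2-en-1-one | CCN(CC)/C(=C/C(=O)c1c(O[Si](C)(C)C(C)(C)C)c(OC)c(OC)c(OCc2ccccc2)c1OC)c1c(OC)cccc1OCc1ccccc1
F9 | step 2 | methyl methoxyacetate | COCC(=O)OC
F10 | step 2 | methyl 4-acetoxy-2-methoxy-3-oxobutanoate (racemic) | COC(C(=O)COC(C)=O)C(=O)OC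
A1 | alternative 1 | 5-[2-(benzyloxy)-6-methoxyphenyl]-3-[3,4,6-trimethoxy-2,5-bis(methoxymethoxy)phenyl]-1,2-oxazole | COCOc1c(OC)c(OC)c(OCOC)c(OC)c1-c1cc(-c2c(OC)cccc2OCc2ccccc2)on1
A2 | alternative 1 | 3,4,6-trimethoxy-2,5-bis(methoxymethoxy)benzonitrile oxide | COCOc1c(OC)c(OC)c(OCOC)c(OC)c1C#[N+][O-]
A3 | alternative 2 | 3-[5-(benzyloxy)-2-hydroxy-3,4,6-trimethoxybenzoyl]-5-methoxy-2H-chromen-2-one | O=c1oc2cccc(OC)c2cc1C(=O)c1c(O)c(OC)c(OC)c(OCc2ccccc2)c1OC
A4 | alternative 2 | 6-(benzyloxy)-5,7,8-trimethoxy-4-oxo-4H-chromene-3-carboxylic acid | O=C(O)c1coc2c(OC)c(OC)c(OCc3ccccc3)c(OC)c2c1=O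
A5 | alternative 2 | 3-methoxy-2-(trimethylsilyl)phenyl trifluoromethanesulfonate | COc1cccc(OS(=O)(=O)C(F)(F)F)c1[Si](C)(C)C
A6 | alternative 3 | 6,7-acetonide of 2-[2-(benzyloxy)-6-methoxyphenyl]-6,7-dihydroxy-5,8-dimethoxy-4H-chromen-4-one | COc1cccc(OCc2ccccc2)c1-c1cc(=O)c2c(OC)c3OC(C)(C)Oc3c(OC)c2o1
A7 | alternative 3 | 4,7-dimethoxy-2,2-dimethyl-6-(trimethylsilyl)-1,3-benzodioxol-5-yl trifluoromethanesulfonate | COc1c2OC(C)(C)Oc2c(OC)c(OS(=O)(=O)C(F)(F)F)c1[Si](C)(C)C
A8 | alternative 3 | 3-[2-(benzyloxy)-6-methoxyphenyl]prop-2-ynoic acid | COc1cccc(OCc2ccccc2)c1C#CC(=O)O
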